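**Retrosynthetic overview**
- The strategy rests on ring B. C1' carries chroman C3, C2' and C4' carry oxygen, the prenyl group sits on C3' between the two oxygens, and C5' and C6' carry hydrogen. A 4-substituted cyclobutenone and a substituted siloxyalkyne lay down this sequence (alkyl, OH, alkyne substituent, OSi, H, H) in one operation.
- After a final desilylation, ring B is cut at C2'–C3', C4'–C5' and C1'–C2' into 4-(chroman-3-yl)cyclobutenone 28 and prenyl siloxyalkyne 33.
- 28 comes from carbonyl transposition of 3-ethoxycyclobutenone 26, which comes from the ketene of chroman-3-ylacetic acid 22 and ethoxyacetylene.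
- Ring C is closed by Mitsunobu etherification. C3 is set by Evans alkylation of a 3-arylpropanoyl oxazolidinone with tert-butyl bromoacetate. Ring A is 2,4,6-trihydroxybenzaldehyde after C-prenylation and ordered O-alkylation.
- Order of rings: A (bought), C (step 10), the sacrificial four-membered ring (step 13), B (step 17).

Key step: step 17

Abbreviations: prenyl = 3-methylbut-2-enyl; TIPS = triisopropylsilyl; ArA = 4,6-bis(allyloxy)-2-methoxy-3-prenylphenyl; Chr = (3R)-5-methoxy-6-prenyl-7-(triisopropylsilyloxy)chroman-3-yl.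
Assumption: the stereocentre on the four-membered ring of 26, 27 and 28 is carried as a mixture of epimers, because that carbon becomes the planar C1' of ring B.

Step 1
Reactants: 1 2,4,6-trihydroxybenzaldehyde; 2 prenyl bromide (1-bromo-3-methylbut-2-ene)
Product: 3 2,4,6-trihydroxy-3-prenylbenzaldehyde
Conditions: KOH (1 equiv), H2O, 0 °C to rt, 2 (0.9 equiv) added slowly
Reagents that add atoms: none
Why: C-alkylation of an ambident phloroglucinol phenoxide is favoured in water, C3 and C5 of 1 are equivalent so only one mono-prenyl isomer can form, and a deficit of 2 limits a second alkylation.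

Step 2
Reactants: 3 2,4,6-trihydroxy-3-prenylbenzaldehyde
Product: 4 4,6-bis(allyloxy)-2-hydroxy-3-prenylbenzaldehyde
Conditions: allyl bromide (2.1 equiv), K2CO3, acetone, reflux
Reagents that add atoms: allyl bromide, C=CCBr
Why: In this Williamson etherification the para 4-OH and the open 6-OH should react, while the 2-OH stays free because it is hydrogen-bonded to the aldehyde and squeezed between CHO and prenyl.

Step 3
Reactants: 4 4,6-bis(allyloxy)-2-hydroxy-3-prenylbenzaldehyde
Product: 5 4,6-bis(allyloxy)-2-methoxy-3-prenylbenzaldehyde (ArA-CHO)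
Conditions: MeI, K2CO3, DMF, 40 °C
Reagents that add atoms: iodomethane, CI
Why: Williamson methylation in a polar solvent puts the methyl group on the only oxygen left, the future O5 next to the prenyl group.

Step 4
Reactants: 5 ArA-CHO; 6 Meldrum's acid (2,2-dimethyl-1,3-dioxane-4,6-dione)
Product: 8 5-(ArA-methyl)-2,2-dimethyl-1,3-dioxane-4,6-dione, via arylidene Meldrum's acid 7 (not isolated)
Conditions: Hantzsch ester (diethyl 2,6-dimethyl-1,4-dihydropyridine-3,5-dicarboxylate), L-proline (20 mol %), EtOH, rt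
Reagents that add atoms: none
Why: Knoevenagel condensation is followed in situ by transfer hydrogenation (organocatalytic reductive alkylation of Meldrum's acid), and hydride goes only to the doubly activated alkene of 7, so the allyl and prenyl alkenes are spared.

Step 5
Reactants: 8 5-(ArA-methyl)-2,2-dimethyl-1,3-dioxane-4,6-dione
Product: 10 3-(ArA)propanoic acid, via arylmethylmalonic acid 9 (not isolated)
Conditions: pyridine/H2O (10:1), 100 °C
Reagents that add atoms: water, O
Why: Hydrolytic opening of the acylal and decarboxylation of malonic acid 9 run under weakly basic conditions, well below the temperature at which aryl allyl ethers undergo Claisen rearrangement.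

Step 6
Reactants: 10 3-(ArA)propanoic acid; 11 (S)-4-benzyloxazolidin-2-one
Product: 13 (S)-4-benzyl-3-[3-(ArA)propanoyl]oxazolidin-2-one, via mixed pivalic anhydride 12 (not isolated)
Conditions: t-BuCOCl, Et3N, THF, −20 to 0 °C; then LiCl, 11, rt
Reagents that add atoms: pivaloyl chloride, CC(C)(C)C(=O)Cl (its acyl group is held only in 12)
Why: In this N-acylation of the Evans auxiliary through a mixed anhydride, the lithium-complexed oxazolidinone attacks the unhindered carbonyl of 12.

Step 7
Reactants: 13 (S)-4-benzyl-3-[3-(ArA)propanoyl]oxazolidin-2-one; 14 tert-butyl bromoacetate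
Product: 16 tert-butyl (3R)-3-(ArA-methyl)-4-[(4S)-4-benzyl-2-oxooxazolidin-3-yl]-4-oxobutanoate, via sodium (Z)-enolate 15 (not isolated)
Conditions: NaN(SiMe3)2, THF, −78 °C; 14 (3 equiv), −78 to −30 °C
Reagents that add atoms: NaN(SiMe3)2, C[Si](C)(C)[N-][Si](C)(C)C.[Na+] (sodium is held only in 15)
Why: In this Evans asymmetric alkylation the benzyl group of the (S)-auxiliary shields one face of the chelated (Z)-enolate 15, so the bromoacetate enters from the other face and sets the future C3 as (R).

Step 8
Reactants: 16 tert-butyl (3R)-3-(ArA-methyl)-4-[(4S)-4-benzyl-2-oxooxazolidin-3-yl]-4-oxobutanoate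
Product: 17 tert-butyl (3R)-4-(ArA)-3-(hydroxymethyl)butanoate
Conditions: LiBH4, MeOH (1 equiv), Et2O, 0 °C; pH 7 work-up
Reagents that add atoms: none
Why: In this reductive removal of the auxiliary, LiBH4 attacks the activated exocyclic imide carbonyl faster than the hindered tert-butyl ester, the stereocentre is not involved, and a cold neutral work-up avoids lactonisation.

Step 9
Reactants: 17 tert-butyl (3R)-4-(ArA)-3-(hydroxymethyl)butanoate
Product: 18 tert-butyl (3R)-4-(4,6-dihydroxy-2-methoxy-3-prenylphenyl)-3-(hydroxymethyl)butanoate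
Conditions: Pd(PPh3)4 (5 mol %), morpholine (10 equiv), THF, rt
Reagents that add atoms: none
Why: In this Tsuji–Trost deallylation, zerovalent palladium ionises only the aryl O-allyl ethers to π-allyl complexes that morpholine traps, while the C-bound prenyl group has no leaving group and the medium is neutral.

Step 10
Reactants: 18 tert-butyl (3R)-4-(4,6-dihydroxy-2-methoxy-3-prenylphenyl)-3-(hydroxymethyl)butanoate
Product: 19 tert-butyl 2-[(3R)-7-hydroxy-5-methoxy-6-prenylchroman-3-yl]acetate
Conditions: PPh3, diisopropyl azodicarboxylate, THF (0.02 M), 0 °C to rt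
Reagents that add atoms: none
Why: Intramolecular Mitsunobu etherification (6-exo-tet SN2 at the primary carbon) closes ring C, because only the hydroxyl ortho to the side chain can reach the activated carbon, the other ortho oxygen is methylated, dilution suppresses intermolecular attack by the distal phenol, and C3 is a spectator.

Step 11
Reactants: 19 tert-butyl 2-[(3R)-7-hydroxy-5-methoxy-6-prenylchroman-3-yl]acetate
Product: 20 tert-butyl 2-(Chr)acetate
Conditions: TIPSCl, imidazole, DMF, rt
Reagents that add atoms: chlorotriisopropylsilane, CC(C)[Si](Cl)(C(C)C)C(C)C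
Why: Standard silylation of the single free phenol installs a group that tolerates acid chloride formation, hydride and heat, and that later leaves together with the ring B silyl ether.

Step 12
Reactants: 20 tert-butyl 2-(Chr)acetate
Product: 22 2-(Chr)acetic acid, via trimethylsilyl ester 21 (not isolated)
Conditions: TMSOTf, 2,6-lutidine, CH2Cl2, 0 °C to rt; then pH 5 phosphate buffer
Reagents that add atoms: trimethylsilyl triflate, C[Si](C)(C)OS(=O)(=O)C(F)(F)F (silicon is held only in 21)
Why: In this silyl triflate-mediated cleavage of the tert-butyl ester, the O-silylated ester loses isobutene and the lutidine buffer keeps free acid away from the prenyl alkene and the aryl silyl ether.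

Step 13
Reactants: 22 2-(Chr)acetic acid; 23 ethoxyacetylene
Product: 26 3-ethoxy-4-(Chr)cyclobut-2-en-1-one (both epimers at the ring carbon C4), via acid chloride 24 (not isolated), via monoalkylketene 25 (not isolated)
Conditions: 1-chloro-N,N,2-trimethylprop-1-en-1-amine, CH2Cl2, 0 °C; solution added over 4 h to 23 (5 equiv), Et3N (1.5 equiv), Et2O, rt
Reagents that add atoms: 1-chloro-N,N,2-trimethylprop-1-en-1-amine, CC(C)=C(Cl)N(C)C (chlorine is held only in 24)
Why: Neutral acid chloride formation and dehydrochlorination give the ketene, which undergoes a thermal (2+2) ketene–ynol ether cycloaddition in which the nucleophilic terminal alkyne carbon bonds to the ketene carbonyl carbon, placing Chr next to the ethoxy-bearing carbon, and the new ring stereocentre is uncontrolled and irrelevant.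

Step 14
Reactants: 26 3-ethoxy-4-(Chr)cyclobut-2-en-1-one
Product: 28 4-(Chr)cyclobut-2-en-1-one (both epimers at C4), via cyclobutenol 27 (not isolated)
Conditions: i-Bu2AlH, CH2Cl2, −78 °C; then 1 M HCl, THF, 0 °C; used promptly
Reagents that add atoms: water, O
Why: 1,2-Reduction of the vinylogous ester and acid-induced allylic transposition (Stork–Danheiser type) move the carbonyl to the former ethoxy carbon, so the Chr-bearing sp3 carbon ends up alpha to the new carbonyl (C4), with C2 and C3 as CH.

Step 15
Reactants: 2 prenyl bromide; 29 ethynylmagnesium bromide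
Product: 30 5-methylhex-4-en-1-yne
Conditions: 29 (1.3 equiv, 0.5 M in THF), CuCl (5 mol %), THF, 0 to 40 °C
Reagents that add atoms: none
Why: Copper-catalysed coupling of an alkynyl Grignard reagent with an allylic bromide is the classical route to 1,4-enynes, and attack at the primary carbon of 2 gives the linear prenyl isomer.

Step 16
Reactants: 30 5-methylhex-4-en-1-yne
Product: 33 5-methyl-1-(triisopropylsilyloxy)hex-4-en-1-yne, via lithium acetylide 31 (not isolated), via lithium ynolate 32 (not isolated)
Conditions: n-BuLi, THF, −78 °C; t-BuOOLi (from t-BuOOH and LiN(SiMe3)2, THF, −78 °C), −78 to 0 °C; TIPSOTf, −78 to 0 °C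
Reagents that add atoms: n-butyllithium, CCCC[Li] (lithium is held only in 31 and 32); tert-butyl hydroperoxide, CC(C)(C)OO; triisopropylsilyl triflate, CC(C)[Si](OS(=O)(=O)C(F)(F)F)(C(C)C)C(C)C
Why: Electrophilic oxygen transfer from lithium tert-butyl peroxide oxidises the acetylide to the ynolate, and the bulky silyl triflate then silylates on oxygen rather than carbon to give the siloxyalkyne.

Step 17
Reactants: 28 4-(Chr)cyclobut-2-en-1-one; 33 5-methyl-1-(triisopropylsilyloxy)hex-4-en-1-yne
Product: 38 (3R)-licoricidin 7,4'-bis(triisopropylsilyl) ether (free 2'-OH), via (E)-vinylketene 34 (not isolated), via 4-alkenylcyclobutenone 35 (not isolated), via dienylketene 36 (not isolated), via cyclohexadienone 37 (not isolated)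
Conditions: 33 (1.5 equiv), toluene, 80 °C, 28 added over 2 h; then 110 °C, argon
Reagents that add atoms: none
Why: This is a Danheiser benzannulation in its siloxyalkyne form, in which conrotatory 4π opening of 28, with the bulky Chr group turning outward from either epimer, should give (E)-vinylketene 34, whose ketene C=C adds 33 in a (2+2) cycloaddition to give 35 and the bonds C2'–C3' and C4'–C5'. A second 4π opening gives dienylketene 36, and ring B closes by a 6π electrocyclisation that joins the ketene carbon C2' to the alkene terminus C1' (37), after which enolisation gives the phenol. The regiochemistry needed is prenyl next to the new hydroxyl, and the polarisation of 33 secures it, because the alkyne carbon remote from oxygen is the nucleophilic one and attacks the ketene carbonyl carbon, which leaves the siloxy carbon as C4'. No stereocentre is formed, C3 stays an sp3 carbon throughout, and the medium is neutral, so its configuration and both trisubstituted alkenes should persist. Capture of 34 by 33 has to beat ketene self-reaction and acylation of the product phenol, which slow addition of 28 to excess 33 and the crowding of the 2'-OH between prenyl and Chr should favour. Cyclobutenones carrying one substituent on C4 are an established substrate class for this reaction, giving phenols substituted ortho to the hydroxyl.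

Step 18
Reactants: 38 (3R)-licoricidin 7,4'-bis(triisopropylsilyl) ether
Product: 39 (3R)-licoricidin
Conditions: Bu4NF (2.5 equiv), AcOH (2.5 equiv), THF, 0 °C
Reagents that add atoms: none
Why: Buffered fluoride desilylation removes both aryl silyl ethers without the acid that would cyclise a prenyl group onto a neighbouring phenol.

**Compound list**
1 | 2,4,6-trihydroxybenzaldehyde | O=Cc1c(O)cc(O)cc1O | starting material
2 | prenyl bromide | CC(C)=CCBr | starting material
3 | 2,4,6-trihydroxy-3-prenylbenzaldehyde | O=Cc1c(O)cc(O)c(CC=C(C)C)c1O | intermediate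
4 | 4,6-bis(allyloxy)-2-hydroxy-3-prenylbenzaldehyde | O=Cc1c(OCC=C)cc(OCC=C)c(CC=C(C)C)c1O | intermediate
5 | 4,6-bis(allyloxy)-2-methoxy-3-prenylbenzaldehyde | O=Cc1c(OCC=C)cc(OCC=C)c(CC=C(C)C)c1OC | intermediate
6 | Meldrum's acid | CC1(C)OC(=O)CC(=O)O1 | starting material
7 | 5-(ArA-methylidene) Meldrum's acid | CC1(C)OC(=O)C(=Cc2c(OCC=C)cc(OCC=C)c(CC=C(C)C)c2OC)C(=O)O1 | intermediate
8 | 5-(ArA-methyl) Meldrum's acid | CC1(C)OC(=O)C(Cc2c(OCC=C)cc(OCC=C)c(CC=C(C)C)c2OC)C(=O)O1 | intermediate
9 | 2-(ArA-methyl)malonic acid | OC(=O)C(Cc1c(OCC=C)cc(OCC=C)c(CC=C(C)C)c1OC)C(O)=O | intermediate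
10 | 3-(ArA)propanoic acid | OC(=O)CCc1c(OCC=C)cc(OCC=C)c(CC=C(C)C)c1OC | intermediate
11 | (S)-4-benzyloxazolidin-2-one | O=C1N[C@@H](Cc2ccccc2)CO1 | starting material
12 | mixed pivalic anhydride of 10 | CC(C)(C)C(=O)OC(=O)CCc1c(OCC=C)cc(OCC=C)c(CC=C(C)C)c1OC | intermediate
13 | (S)-4-benzyl-3-[3-(ArA)propanoyl]oxazolidin-2-one | O=C(CCc1c(OCC=C)cc(OCC=C)c(CC=C(C)C)c1OC)N1[C@@H](Cc2ccccc2)COC1=O | intermediate
14 | tert-butyl bromoacetate | CC(C)(C)OC(=O)CBr | starting material
15 | sodium (Z)-enolate of 13 | [Na+].[O-]/C(=C\Cc1c(OCC=C)cc(OCC=C)c(CC=C(C)C)c1OC)N1[C@@H](Cc2ccccc2)COC1=O | intermediate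
16 | tert-butyl (3R)-3-(ArA-methyl)-4-[(4S)-4-benzyl-2-oxooxazolidin-3-yl]-4-oxobutanoate | O=C([C@@H](CC(=O)OC(C)(C)C)Cc1c(OCC=C)cc(OCC=C)c(CC=C(C)C)c1OC)N1[C@@H](Cc2ccccc2)COC1=O | intermediate
17 | tert-butyl (3R)-4-(ArA)-3-(hydroxymethyl)butanoate | OC[C@@H](CC(=O)OC(C)(C)C)Cc1c(OCC=C)cc(OCC=C)c(CC=C(C)C)c1OC | intermediate
18 | tert-butyl (3R)-4-(4,6-dihydroxy-2-methoxy-3-prenylphenyl)-3-(hydroxymethyl)butanoate | OC[C@@H](CC(=O)OC(C)(C)C)Cc1c(O)cc(O)c(CC=C(C)C)c1OC | intermediate
19 | tert-butyl 2-[(3R)-7-hydroxy-5-methoxy-6-prenylchroman-3-yl]acetate | COc1c(CC=C(C)C)c(O)cc2c1C[C@H](CC(=O)OC(C)(C)C)CO2 | intermediate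
20 | tert-butyl 2-(Chr)acetate | COc1c(CC=C(C)C)c(O[Si](C(C)C)(C(C)C)C(C)C)cc2c1C[C@H](CC(=O)OC(C)(C)C)CO2 | intermediate
21 | trimethylsilyl 2-(Chr)acetate | COc1c(CC=C(C)C)c(O[Si](C(C)C)(C(C)C)C(C)C)cc2c1C[C@H](CC(=O)O[Si](C)(C)C)CO2 | intermediate
22 | 2-(Chr)acetic acid | COc1c(CC=C(C)C)c(O[Si](C(C)C)(C(C)C)C(C)C)cc2c1C[C@H](CC(=O)O)CO2 | intermediate
23 | ethoxyacetylene | CCOC#C | starting material
24 | 2-(Chr)acetyl chloride | COc1c(CC=C(C)C)c(O[Si](C(C)C)(C(C)C)C(C)C)cc2c1C[C@H](CC(=O)Cl)CO2 | intermediate
25 | (Chr)ketene | COc1c(CC=C(C)C)c(O[Si](C(C)C)(C(C)C)C(C)C)cc2c1C[C@H](C=C=O)CO2 | intermediate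
26 | 3-ethoxy-4-(Chr)cyclobut-2-en-1-one (epimers at C4) | COc1c(CC=C(C)C)c(O[Si](C(C)C)(C(C)C)C(C)C)cc2c1C[C@H](C1C(=O)C=C1OCC)CO2 | intermediate
27 | 3-ethoxy-4-(Chr)cyclobut-2-en-1-ol (stereoisomers on the four-membered ring) | COc1c(CC=C(C)C)c(O[Si](C(C)C)(C(C)C)C(C)C)cc2c1C[C@H](C1C(O)C=C1OCC)CO2 | intermediate
28 | 4-(Chr)cyclobut-2-en-1-one (epimers at C4) | COc1c(CC=C(C)C)c(O[Si](C(C)C)(C(C)C)C(C)C)cc2c1C[C@H](C1C=CC1=O)CO2 | intermediate
29 | ethynylmagnesium bromide | C#C[Mg]Br | starting material
30 | 5-methylhex-4-en-1-yne | CC(C)=CCC#C | intermediate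
31 | lithium acetylide of 30 | [Li]C#CCC=C(C)C | intermediate
32 | lithium 5-methylhex-4-en-1-yn-1-olate | [Li+].[O-]C#CCC=C(C)C | intermediate
33 | 5-methyl-1-(triisopropylsilyloxy)hex-4-en-1-yne | CC(C)=CCC#CO[Si](C(C)C)(C(C)C)C(C)C | intermediate
34 | (E)-4-(Chr)buta-1,3-dien-1-one (vinylketene) | COc1c(CC=C(C)C)c(O[Si](C(C)C)(C(C)C)C(C)C)cc2c1C[C@H](/C=C/C=C=O)CO2 | intermediate
35 | 4-[(E)-2-(Chr)ethenyl]-2-prenyl-3-(triisopropylsilyloxy)cyclobut-2-en-1-one | COc1c(CC=C(C)C)c(O[Si](C(C)C)(C(C)C)C(C)C)cc2c1C[C@H](/C=C/C1C(=O)C(CC=C(C)C)=C1O[Si](C(C)C)(C(C)C)C(C)C)CO2 | intermediate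
36 | 6-(Chr)-2-prenyl-3-(triisopropylsilyloxy)hexa-1,3,5-trien-1-one (dienylketene) | COc1c(CC=C(C)C)c(O[Si](C(C)C)(C(C)C)C(C)C)cc2c1C[C@H](/C=C/C=C(O[Si](C(C)C)(C(C)C)C(C)C)\C(CC=C(C)C)=C=O)CO2 | intermediate
37 | 6-(Chr)-2-prenyl-3-(triisopropylsilyloxy)cyclohexa-2,4-dien-1-one | COc1c(CC=C(C)C)c(O[Si](C(C)C)(C(C)C)C(C)C)cc2c1C[C@H](C1C=CC(O[Si](C(C)C)(C(C)C)C(C)C)=C(CC=C(C)C)C1=O)CO2 | intermediate
38 | (3R)-licoricidin 7,4'-bis(triisopropylsilyl) ether | COc1c(CC=C(C)C)c(O[Si](C(C)C)(C(C)C)C(C)C)cc2c1C[C@H](c1ccc(O[Si](C(C)C)(C(C)C)C(C)C)c(CC=C(C)C)c1O)CO2 | intermediate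
39 | (3R)-licoricidin | COc1c(CC=C(C)C)c(O)cc2c1C[C@H](c1ccc(O)c(CC=C(C)C)c1O)CO2 | target

Total step count: 18. Longest linear sequence: 16 (steps 1 to 14, then 17 and 18).

**Steps most likely to fail**

1. **Step 17.** The cyclobutenone has no substituent on C2 or C3 and may be consumed by self-condensation before it opens. A share of inward rotation would be followed by a 1,5-hydrogen shift that drains the vinylketene. The vinylketene may also acylate the phenol as it forms.

   The fallback sets out from 20 and comes back at 38 through 34. It makes the same vinylketene from an open-chain diazo ketone at room temperature.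
   - Enolisation of 20 with LiN(i-Pr)2 and oxidation with 2-(phenylsulfonyl)-3-phenyloxaziridine should give the α-hydroxy ester F1.
   - LiAlH4 reduction gives the 1,2-diol F2, and NaIO4 cleavage gives the chroman-3-carbaldehyde F3.
   - Horner–Wadsworth–Emmons olefination with diethyl (3-diazo-2-oxopropyl)phosphonate (LiCl, i-Pr2NEt, MeCN, 0 °C) gives the (E)-diazo enone F4. This mild base is chosen to spare the α-stereocentre.
   - Irradiation of F4 with 33 (Pyrex-filtered mercury lamp, CH2Cl2, rt) triggers a photochemical Wolff rearrangement to 34 at low stationary concentration.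
   - Capture by 33 and warming in toluene then follow the path 35, 36, 37 to 38.

2. **Step 13.** Amine-promoted dimerisation of the monoalkylketene may outrun its capture by the costly, volatile ynol ether, which can only be used in limited excess.

   The fallback sets out from 22 (through 24 and 25) and comes back at 28, or for the isomeric enone at 39.
   - The ketene is generated with Et3N in MeCN that contains ethyl vinyl ether in solvent quantity. The (2+2) cycloaddition should then give the 3-ethoxy-2-(Chr)cyclobutanone F5.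
   - DBU-induced loss of ethanol through the less hindered enolate returns 28 without any hydride step.
   - Enone formed through the other enolate, 2-(Chr)cyclobut-2-en-1-one F6, need not be discarded. With 33 it would give the isomeric 7,2'-bis(silyl) ether F7 (free 4'-OH), and Bu4NF converts F7 into 39 as well.

3. **Step 1.** Over-alkylation on carbon and competing O-alkylation may erode the mono-C-prenylation, and the later regiochemistry then depends on steric discrimination in step 2.

   The fallback sets out from 1 and comes back at 4. It fixes the prenyl position by a sigmatropic shift.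
   - Allyl bromide and K2CO3 give 2,4-bis(allyloxy)-6-hydroxybenzaldehyde F8.
   - 3-Chloro-3-methylbut-1-yne with DBU and CuCl2 (cat.) in MeCN gives the tertiary propargyl ether F9.
   - Semi-hydrogenation (H2, Pd/CaCO3 poisoned with Pb(OAc)2, quinoline) gives the 1,1-dimethylallyl ether F10.
   - Heating F10 in xylene at about 120 °C brings about an aromatic Claisen rearrangement to the only free ortho carbon. This delivers 4 well below the temperature at which the simple allyl ethers rearrange.

**Further compounds**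
F1 | step 17 | tert-butyl 2-hydroxy-2-[(3S)-5-methoxy-6-prenyl-7-(triisopropylsilyloxy)chroman-3-yl]acetate (same spatial arrangement at C3, carbinol epimers) | COc1c(CC=C(C)C)c(O[Si](C(C)C)(C(C)C)C(C)C)cc2c1C[C@H](C(O)C(=O)OC(C)(C)C)CO2
F2 | step 17 | 1-[(3S)-5-methoxy-6-prenyl-7-(triisopropylsilyloxy)chroman-3-yl]ethane-1,2-diol | COc1c(CC=C(C)C)c(O[Si](C(C)C)(C(C)C)C(C)C)cc2c1C[C@H](C(O)CO)CO2
F3 | step 17 | (3S)-5-methoxy-6-prenyl-7-(triisopropylsilyloxy)chroman-3-carbaldehyde | COc1c(CC=C(C)C)c(O[Si](C(C)C)(C(C)C)C(C)C)cc2c1C[C@H](C=O)CO2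
F4 | step 17 | (E)-1-diazo-4-(Chr)but-3-en-2-one | COc1c(CC=C(C)C)c(O[Si](C(C)C)(C(C)C)C(C)C)cc2c1C[C@H](/C=C/C(=O)C=[N+]=[N-])CO2
F5 | step 13 | 3-ethoxy-2-(Chr)cyclobutan-1-one | COc1c(CC=C(C)C)c(O[Si](C(C)C)(C(C)C)C(C)C)cc2c1C[C@H](C1C(=O)CC1OCC)CO2
F6 | step 13 | 2-(Chr)cyclobut-2-en-1-one | COc1c(CC=C(C)C)c(O[Si](C(C)C)(C(C)C)C(C)C)cc2c1C[C@H](C1=CCC1=O)CO2
F7 | step 13 | (3R)-licoricidin 7,2'-bis(triisopropylsilyl) ether | COc1c(CC=C(C)C)c(O[Si](C(C)C)(C(C)C)C(C)C)cc2c1C[C@H](c1ccc(O)c(CC=C(C)C)c1O[Si](C(C)C)(C(C)C)C(C)C)CO2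
F8 | step 1 | 2,4-bis(allyloxy)-6-hydroxybenzaldehyde | O=Cc1c(O)cc(OCC=C)cc1OCC=C
F9 | step 1 | 2,4-bis(allyloxy)-6-[(2-methylbut-3-yn-2-yl)oxy]benzaldehyde | O=Cc1c(OC(C)(C)C#C)cc(OCC=C)cc1OCC=C
F10 | step 1 | 2,4-bis(allyloxy)-6-[(2-methylbut-3-en-2-yl)oxy]benzaldehyde | O=Cc1c(OC(C)(C)C=C)cc(OCC=C)cc1OCC=C
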